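The nucleophile is the charge to watch in this flask.

in all of them: electrophile 10 mM
- epsilon: nucleophile 20 mM; run made earlier
- delta: nucleophile 45 mM; run made earlier
- flask: nucleophile 30.0 mM; time 12 min

| run | time / min | electrophile / % | target / % |
|---|---|---|---|
| epsilon | 0.833 | 75.0 | 18.4 |
| epsilon | 1.33 | 65.9 | 22.9 |
| epsilon | 2.00 | 56.2 | 23.9 |
| epsilon | 2.50 | 51.4 | 24.6 |
| epsilon | 4.00 | 41.4 | 23.3 |
| epsilon | 6.00 | 33.5 | 19.9 |
| epsilon | 10.0 | 25.3 | 18.5 |
| delta | 0.500 | 65.6 | 23.8 |
| delta | 1.33 | 37.5 | 27.0 |
| delta | 2.50 | 20.8 | 18.5 |
| delta | 4.00 | 10.7 | 11.2 |
| delta | 6.00 | 5.1 | 7.3 |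
| delta | 8.00 | 2.2 | 4.1 |
| delta | 10.0 | 1.8 | 2.9 |

(scatter of a reading: 0.5 percentage points)

* part of the electrophile that has reacted at 12 min
* share of the unused nucleophile that is free and not bound as protonated nucleophile, at 12 min

- what was read earlier has a scatter of 0.5 percentage points, one standard deviation
- the earlier runs do not show how much of nucleophile is bound; that part of a forecast is a guess

The first delta reading, taken with the nucleophile near its charge, gives the electrophile a rate constant k of 0.0187 mM⁻¹ min⁻¹. Late in the epsilon run, the electrophile's decay divided by k reads as 3.75 mM of free nucleophile, with 7.06 mM of electrophile reacted. The spend s, nucleophile lost from the free pool per electrophile reacted, is then 2.30.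

Take the nucleophile first. The flask's charge, divided by s, reaches 13.0 mM of electrophile, more than the amount charged, so the electrophile stays the limiting reagent. The epsilon charge reaches 8.69 mM. Next, taking s as a constant read from that one stretch of the epsilon run, an assumption of this reckoning, the estimated surplus f of free nucleophile after full reaction is 6.98 mM in this flask. Last comes time: the electrophile's half-life is estimated at 1.23 min at the charge, and on the same assumption it lengthens toward 5.30 min as the free pool nears f. Integrating with free nucleophile equal to f plus s times the electrophile left, my reckoning gives 94.2% reacted. The earlier runs do not show how much of the nucleophile is bound, so this reckoning commits to no free share.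

The forecast, holding that “acid released in the first step must tie up nucleophile”, gives 92% reacted and 45% free.

The flask gives 92.4% reacted and 39.2% free.

    nucleophile + target → over-reaction product (k = 0.530 M⁻¹ s⁻¹)
    electrophile + nucleophile → acid set free + target (k = 0.340 M⁻¹ s⁻¹)
    target ⇌ isomer of the product (K = 0.820, k = 0.00230 s⁻¹)
    nucleophile + acid set free ⇌ protonated nucleophile, settled at all times (K = 1500 M⁻¹)

From the epsilon run at its last reading, 74.3%, changing the nucleophile by itself gives 90.5%, and changing the time by itself gives 76.6%. The flask's own spend at 12.0 min is 2.67, above s. With s, the neighbouring flask holding 12 mM of nucleophile reaches 52.1% of its electrophile, and that flask has reacted 55.4%.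

The readings are simulated for substances that don't exist; scatter was added.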